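## Retrosynthetic overview

1. Labels: unit 1 has rings A (benzo, C4a–C8a), C (pyranone) and B (1,4-phenylene). Unit 2 has rings D (benzo), F (pyranone) and E (4-hydroxyphenyl). Rings B and D are joined by the C4'–O–C6'' ether.
2. The end game is hydrogenolysis of five benzyl ethers. Before it, ring E and C2'' are added by a rhodium-catalysed asymmetric 1,4-arylation of the ring F chromone.
3. Key disconnection: ring C is cut at O1–C8a and C4–C4a in one stroke. This gives 3,5-bis(benzyloxy)benzyne (ring A) and an (S)-β-silyloxy Weinreb amide that already holds C2, C3, C4 and rings B, D and F.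
4. Enabling feature: on ring A, O1 (on C8a) and acyl carbon C4 (on C4a) are ortho neighbours, C4a is flanked by the C5 oxygen, and O1–C2–C3–C4 is a β-oxy-acyl chain. An aryne whose C5 oxygen sits beside the triple bond therefore takes oxygen at C8a and the carbanion at C4a.
5. The amide comes from 4-fluorobenzaldehyde (SNAr, Reformatsky, oxidation, Noyori hydrogenation setting C2) and phloroacetophenone (Elbs oxidation installs the C6'' oxygen, enaminone closure makes ring F). Rings close in the order F, then C.

Key step: step 11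

Assumption: 3,5-bis(benzyloxy)phenol and 2-bromo-N-methoxy-N-methylacetamide are taken as catalogue chemicals; double-primed locants refer to unit 2.

## Route

Step 1
Reactants: 1 2',4',6'-trihydroxyacetophenone
Product: 2 1-[2,4-bis(benzyloxy)-6-hydroxyphenyl]ethan-1-one
Conditions: BnBr (2.1 equiv), K2CO3 (2.2 equiv), DMF, rt → 50 °C
Reagents that add atoms: benzyl bromide, BrCc1ccccc1
Why: Williamson ether synthesis in which the para hydroxyl and one ortho hydroxyl are alkylated, while the remaining ortho hydroxyl is locked in a hydrogen bond to the acetyl oxygen, is the least nucleophilic and stays free.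

Step 2
Reactants: 2 1-[2,4-bis(benzyloxy)-6-hydroxyphenyl]ethan-1-one
Product: 4 1-[2,4-bis(benzyloxy)-3,6-dihydroxyphenyl]ethan-1-one, via aryl sulfate 3 (not isolated)
Conditions: K2S2O8, aq NaOH, pyridine, 0 °C → rt; then HCl to pH 1, 70 °C
Reagents that add atoms: potassium peroxodisulfate, [K+].[K+].[O-]S(=O)(=O)OOS(=O)(=O)[O-]
Why: Elbs persulfate oxidation, in which the phenoxide of 2 attacks the peroxide oxygen through its only free para carbon (between the two benzyloxy groups) and acid hydrolysis of sulfate 3 frees the new hydroxyl, as is known for the 4,6-dimethoxy analogue.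

Step 3
Reactants: 4 1-[2,4-bis(benzyloxy)-3,6-dihydroxyphenyl]ethan-1-one; 5 4-fluorobenzaldehyde
Product: 6 4-[3-acetyl-2,6-bis(benzyloxy)-4-hydroxyphenoxy]benzaldehyde
Conditions: K2CO3, DMF, 80 °C, Ar
Reagents that add atoms: none
Why: Nucleophilic aromatic substitution (SNAr), in which the electron-rich non-chelated phenoxide between the benzyloxy groups displaces fluoride para to the formyl group, while the ortho-acyl phenoxide is delocalised, chelated and far less nucleophilic.

Step 4
Reactants: 6 4-[3-acetyl-2,6-bis(benzyloxy)-4-hydroxyphenoxy]benzaldehyde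
Product: 8 4-{[5,7-bis(benzyloxy)-4-oxo-4H-chromen-6-yl]oxy}benzaldehyde, via enaminone 7 (not isolated)
Conditions: Me2NCH(OMe)2, toluene, 95 °C; evaporate; conc. HCl, CH2Cl2, 40 °C
Reagents that add atoms: N,N-dimethylformamide dimethyl acetal, COC(OC)N(C)C
Why: Standard enaminone chromone synthesis, in which the methyl ketone condenses with the amide acetal and acid drives addition–elimination of the only free phenol, closing ring F and fixing the aryloxy group at C6''.

Step 5
Reactants: 8 4-{[5,7-bis(benzyloxy)-4-oxo-4H-chromen-6-yl]oxy}benzaldehyde; 9 2-bromo-N-methoxy-N-methylacetamide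
Product: 12 rac-3-(4-{[5,7-bis(benzyloxy)-4-oxo-4H-chromen-6-yl]oxy}phenyl)-3-hydroxy-N-methoxy-N-methylpropanamide, via Reformatsky reagent 10 (not isolated), via zinc aldolate 11 (not isolated)
Conditions: Zn dust (activated with cat. TMSCl), THF, 40 °C; then 0.5 M HCl, 0 °C
Reagents that add atoms: none
Why: Reformatsky reaction, in which the weakly basic zinc amide enolate adds to the aldehyde only and leaves the vinylogous-ester carbonyl of the chromone alone.

Step 6
Reactants: 12 rac-β-hydroxy Weinreb amide
Product: 13 3-(4-{[5,7-bis(benzyloxy)-4-oxo-4H-chromen-6-yl]oxy}phenyl)-N-methoxy-N-methyl-3-oxopropanamide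
Conditions: Dess–Martin periodinane, CH2Cl2, 0 °C → rt
Reagents that add atoms: none
Why: Dess–Martin oxidation of a benzylic secondary alcohol under neutral conditions erases the racemic centre and gives the β-keto amide for the asymmetric reduction, without effect on the chromone, the benzyl ethers or the N–O bond.

Step 7
Reactants: 13 β-keto Weinreb amide
Product: 14 (3S)-3-(4-{[5,7-bis(benzyloxy)-4-oxo-4H-chromen-6-yl]oxy}phenyl)-3-hydroxy-N-methoxy-N-methylpropanamide
Conditions: [RuCl(p-cymene)((R)-SEGPHOS)]Cl (1 mol%), H2 (30 atm), MeOH/CH2Cl2 3:1, 50 °C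
Reagents that add atoms: none
Why: Noyori asymmetric hydrogenation of a β-keto acid derivative, in which chelation of the ketone and amide carbonyls to ruthenium lets the (R)-biaryl diphosphine deliver hydride to the face that gives the (S)-aryl carbinol (the sense known for aroylacetates), while the non-chelating chromone carbonyl and the benzyl ethers are not reduced.

Step 8
Reactants: 14 (S)-β-hydroxy Weinreb amide
Product: 15 (3S)-3-(4-{[5,7-bis(benzyloxy)-4-oxo-4H-chromen-6-yl]oxy}phenyl)-N-methoxy-N-methyl-3-[(trimethylsilyl)oxy]propanamide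
Conditions: TMSCl, imidazole, CH2Cl2, 0 °C; short pad of Et3N-washed silica
Reagents that add atoms: chlorotrimethylsilane, C[Si](C)(C)Cl
Why: Standard silylation of a secondary alcohol turns the O–H, which would protonate the aryl anion of step 11, into a fluoride-labile latent alkoxide without touching the stereocentre.

Step 9
Reactants: 16 3,5-bis(benzyloxy)phenol
Product: 17 3,5-bis(benzyloxy)-2-bromophenol
Conditions: NBS (1.0 equiv), CH2Cl2, −78 °C → 0 °C
Reagents that add atoms: N-bromosuccinimide, O=C1CCC(=O)N1Br
Why: Electrophilic aromatic bromination at C2, which is ortho to the free hydroxyl and para to a benzyloxy group, in preference to C4, which is crowded between two benzyloxy groups.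

Step 10
Reactants: 17 3,5-bis(benzyloxy)-2-bromophenol
Product: 21 3,5-bis(benzyloxy)-2-(trimethylsilyl)phenyl trifluoromethanesulfonate, via silyl ether 18 (not isolated), via aryllithium 19 (not isolated), via lithium phenoxide 20 (not isolated)
Conditions: (Me3Si)2NH, THF, 70 °C, evaporate; n-BuLi, THF, −78 °C; Tf2O, −78 °C → 0 °C
Reagents that add atoms: hexamethyldisilazane, C[Si](C)(C)N[Si](C)(C)C; trifluoromethanesulfonic anhydride, O=S(=O)(OS(=O)(=O)C(F)(F)F)C(F)(F)F
Why: This is the standard sequence to o-silylaryl triflates, namely O-silylation, fast bromine–lithium exchange, retro-Brook O-to-C silyl migration and triflation of the resulting phenoxide, with the exchange outrunning benzylic deprotonation at low temperature.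

Step 11
Reactants: 15 (S)-β-(trimethylsilyloxy) Weinreb amide; 21 3,5-bis(benzyloxy)-2-(trimethylsilyl)phenyl trifluoromethanesulfonate
Product: 26 (2S)-5,7-bis(benzyloxy)-2-(4-{[5,7-bis(benzyloxy)-4-oxo-4H-chromen-6-yl]oxy}phenyl)-2,3-dihydro-4H-chromen-4-one, via cesium alkoxide 22 (not isolated), via aryne 23 (not isolated), via arylcesium 24 (not isolated), via cesium hemiaminalate 25 (not isolated)
Conditions: 15, CsF (4 equiv), 18-crown-6 (1 equiv), THF, 0 °C; 21 (1.4 equiv) added over 4 h, 0 °C → rt; AcOH quench at 0 °C, pH 5 buffer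
Reagents that add atoms: none
Why: Proposed new method: fluoride strips the O–SiMe3 group of 15 and, more slowly, the C–SiMe3 group of 21, so that alkoxide 22 meets aryne 23 in a proton-free medium and adds through oxygen to give arylcesium 24, whose carbanion attacks the tethered N-methoxy-N-methylamide carbonyl to give hemiaminalate 25, which should persist until the acetic acid quench and then lose MeNHOMe to give ketone 26. The closest known reaction types are the aryne–salicylate annulation to xanthones, the aryne ring expansion of β-lactams to 2,3-dihydroquinolin-4-ones, the O-arylation of aliphatic alcohols by arynes and the Parham cyclisation of 3-(2-haloaryloxy)propanoic Weinreb amides to chroman-4-ones, and what has not been shown is their union on an aliphatic β-oxido amide. Ring C closes by intermolecular O1–C8a bond formation followed by a 6-exo-trig attack of C4a on C4. No stereocentre of the product is created, since C2 is carried in from 15 with retention because none of its four bonds is touched, and the transient C4 hemiaminal centre is erased at work-up. The regioselectivity needed is secured by the benzyloxy group beside the triple bond, whose inductive pull distorts the aryne so that the nucleophile adds to the distal carbon (future C8a) and the charge develops on the adjacent carbon (future C4a), which gives only the 5,7-dioxygenation pattern. Configurational integrity and chemoselectivity are secured by the amide (a poor enolate leaving group, hence little retro-aldol or E1cB loss, and neither a ketone nor a free alkoxide leaving group in the basic medium), by the silyl ether (no O–H to protonate 24), by THF instead of an acidic solvent, and by the chromone spectator, which has no stereocentre and no acidic C–H.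

Step 12
Reactants: 26 flavanone–chromone; 27 4-(benzyloxy)phenylboronic acid
Product: 28 (2S)-5,7-bis(benzyloxy)-2-[4-({(2S)-5,7-bis(benzyloxy)-2-[4-(benzyloxy)phenyl]-4-oxo-3,4-dihydro-2H-chromen-6-yl}oxy)phenyl]-2,3-dihydro-4H-chromen-4-one
Conditions: 27 (3 equiv), [Rh(OH)(cod)]2 (2.5 mol%), (S)-MeO-F12-BIPHEP (5.5 mol%), CH2Cl2/H2O 10:1, rt
Reagents that add atoms: none
Why: Hayashi–Miyaura asymmetric 1,4-addition, a known route from chromones (5,7-dioxygenated ones included) to flavanones, in which the aryl–rhodium species with the electron-poor (S)-biaryl diphosphine carbometalates C2''=C3'' from the face that gives the (2''S) centre (the sense shown by (S)-biaryl diphosphines with cyclic enones) under pure catalyst control, while the hindered ring C ketone is inert and the near-neutral medium leaves C2 untouched.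

Step 13
Reactants: 28 pentabenzyl ether
Product: 29 (2S,2''S)-2,3,2'',3''-tetrahydrohinokiflavone (target)
Conditions: H2 (1 atm), 10% Pd/C, THF/MeOH 1:1, rt
Reagents that add atoms: none
Why: Catalytic hydrogenolysis of aryl benzyl ethers under neutral conditions, well precedented for benzylated flavanones, frees all five phenols without enolisation, so both stereocentres are kept.

## Compound list

1 | 2',4',6'-trihydroxyacetophenone | CC(=O)c1c(O)cc(O)cc1O | starting material
2 | 1-[2,4-bis(benzyloxy)-6-hydroxyphenyl]ethan-1-one | CC(=O)c1c(O)cc(OCc2ccccc2)cc1OCc1ccccc1 | intermediate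
3 | potassium 3-acetyl-2,6-bis(benzyloxy)-4-hydroxyphenyl sulfate | CC(=O)c1c(O)cc(OCc2ccccc2)c(OS(=O)(=O)[O-])c1OCc1ccccc1.[K+] | intermediate
4 | 1-[2,4-bis(benzyloxy)-3,6-dihydroxyphenyl]ethan-1-one | CC(=O)c1c(O)cc(OCc2ccccc2)c(O)c1OCc1ccccc1 | intermediate
5 | 4-fluorobenzaldehyde | O=Cc1ccc(F)cc1 | starting material
6 | 4-[3-acetyl-2,6-bis(benzyloxy)-4-hydroxyphenoxy]benzaldehyde | CC(=O)c1c(O)cc(OCc2ccccc2)c(Oc2ccc(C=O)cc2)c1OCc1ccccc1 | intermediate
7 | (E)-enaminone of 6 | CN(C)/C=C/C(=O)c1c(O)cc(OCc2ccccc2)c(Oc2ccc(C=O)cc2)c1OCc1ccccc1 | intermediate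
8 | 4-{[5,7-bis(benzyloxy)-4-oxo-4H-chromen-6-yl]oxy}benzaldehyde | O=Cc1ccc(Oc2c(OCc3ccccc3)cc3occc(=O)c3c2OCc2ccccc2)cc1 | intermediate
9 | 2-bromo-N-methoxy-N-methylacetamide | CON(C)C(=O)CBr | starting material
10 | bromo{2-[methoxy(methyl)amino]-2-oxoethyl}zinc | CON(C)C(=O)C[Zn]Br | intermediate
11 | bromozinc aldolate of 12 | CON(C)C(=O)CC(O[Zn]Br)c1ccc(Oc2c(OCc3ccccc3)cc3occc(=O)c3c2OCc2ccccc2)cc1 | intermediate
12 | rac-β-hydroxy Weinreb amide | CON(C)C(=O)CC(O)c1ccc(Oc2c(OCc3ccccc3)cc3occc(=O)c3c2OCc2ccccc2)cc1 | intermediate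
13 | β-keto Weinreb amide | CON(C)C(=O)CC(=O)c1ccc(Oc2c(OCc3ccccc3)cc3occc(=O)c3c2OCc2ccccc2)cc1 | intermediate
14 | (3S)-β-hydroxy Weinreb amide | CON(C)C(=O)C[C@@H](c1ccc(Oc2c(OCc3ccccc3)cc3occc(=O)c3c2OCc2ccccc2)cc1)O | intermediate
15 | (3S)-β-(trimethylsilyloxy) Weinreb amide | CON(C)C(=O)C[C@@H](c1ccc(Oc2c(OCc3ccccc3)cc3occc(=O)c3c2OCc2ccccc2)cc1)O[Si](C)(C)C | intermediate
16 | 3,5-bis(benzyloxy)phenol | Oc1cc(OCc2ccccc2)cc(OCc2ccccc2)c1 | starting material
17 | 3,5-bis(benzyloxy)-2-bromophenol | Oc1cc(OCc2ccccc2)cc(OCc2ccccc2)c1Br | intermediate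
18 | [3,5-bis(benzyloxy)-2-bromophenoxy]trimethylsilane | C[Si](C)(C)Oc1cc(OCc2ccccc2)cc(OCc2ccccc2)c1Br | intermediate
19 | {2,4-bis(benzyloxy)-6-[(trimethylsilyl)oxy]phenyl}lithium | C[Si](C)(C)Oc1cc(OCc2ccccc2)cc(OCc2ccccc2)c1[Li] | intermediate
20 | lithium 3,5-bis(benzyloxy)-2-(trimethylsilyl)phenoxide | [Li+].[O-]c1cc(OCc2ccccc2)cc(OCc2ccccc2)c1[Si](C)(C)C | intermediate
21 | 3,5-bis(benzyloxy)-2-(trimethylsilyl)phenyl trifluoromethanesulfonate | C[Si](C)(C)c1c(OS(=O)(=O)C(F)(F)F)cc(OCc2ccccc2)cc1OCc1ccccc1 | intermediate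
22 | cesium (S)-alkoxide from 15 | CON(C)C(=O)C[C@@H](c1ccc(Oc2c(OCc3ccccc3)cc3occc(=O)c3c2OCc2ccccc2)cc1)[O-].[Cs+] | intermediate
23 | 3,5-bis(benzyloxy)benzyne | C1#CC(OCc2ccccc2)=CC(OCc2ccccc2)=C1 | intermediate
24 | arylcesium O-adduct of 22 and 23 | CON(C)C(=O)C[C@@H](c1ccc(Oc2c(OCc3ccccc3)cc3occc(=O)c3c2OCc2ccccc2)cc1)Oc1cc(OCc2ccccc2)cc(OCc2ccccc2)[c-]1.[Cs+] | intermediate
25 | cesium C4 hemiaminalate (C4 epimers) | CON(C)C1([O-])C[C@@H](c2ccc(Oc3c(OCc4ccccc4)cc4occc(=O)c4c3OCc3ccccc3)cc2)Oc2cc(OCc3ccccc3)cc(OCc3ccccc3)c21.[Cs+] | intermediate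
26 | (2S)-flavanone–chromone, tetrabenzyl ether | O=C1C[C@@H](c2ccc(Oc3c(OCc4ccccc4)cc4occc(=O)c4c3OCc3ccccc3)cc2)Oc2cc(OCc3ccccc3)cc(OCc3ccccc3)c21 | intermediate
27 | 4-(benzyloxy)phenylboronic acid | OB(O)c1ccc(OCc2ccccc2)cc1 | starting material
28 | (2S,2''S)-biflavanone pentabenzyl ether | O=C1C[C@@H](c2ccc(Oc3c(OCc4ccccc4)cc4c(c3OCc3ccccc3)C(=O)C[C@@H](c3ccc(OCc5ccccc5)cc3)O4)cc2)Oc2cc(OCc3ccccc3)cc(OCc3ccccc3)c21 | intermediate
29 | (2S,2''S)-2,3,2'',3''-tetrahydrohinokiflavone | O=C1C[C@@H](c2ccc(Oc3c(O)cc4c(c3O)C(=O)C[C@@H](c3ccc(O)cc3)O4)cc2)Oc2cc(O)cc(O)c21 | target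

## Step count and risks

Total step count: 13. Longest linear sequence: 11 (steps 1–8, then 11–13). Steps 9 and 10 form the side branch to the aryne precursor.

**Risk 1, step 11.** What may go wrong:
- The aryl anion may be protonated or may abstract an α-hydrogen before acyl capture.
- The hindered alkoxide may capture the aryne too slowly.
- The alkoxide may add to C2'' of the chromone.
- The hemiaminalate may collapse early, after which base would open the new ring.

The fallback uses known chemistry, sets out from 2 and 8 and returns at 26. The dianion of 2 (LiN(SiMe3)2, THF, −78 °C) is C-acylated with di-tert-butyl dicarbonate to tert-butyl 3-[2,4-bis(benzyloxy)-6-hydroxyphenyl]-3-oxopropanoate F1. Knoevenagel condensation of this ester with aldehyde 8 (piperidinium acetate, toluene, 4 Å sieves) gives the alkylidene β-keto ester F2. A cinchona-derived bifunctional thiourea, in the pseudoenantiomeric form that leads to the 2S series, then promotes the known enantioselective intramolecular oxa-Michael addition (6-endo-trig) to the (2S)-3-(tert-butoxycarbonyl)flavanone F3. TsOH in toluene at 80 °C removes the activating ester by dealkylation and decarboxylation to give 26. Ring C remains the last ring to be closed.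

**Risk 2, step 2.** What may go wrong:
- Conversion may be low because the lipophilic phenoxide dissolves poorly in aqueous alkali.
- The hydroquinone may be over-oxidised.
- The benzyl group next to the carbonyl may be lost during the acid hydrolysis.

The fallback sets out from 2 and returns at 4. Teuber oxidation with (KSO3)2NO (KH2PO4 buffer, acetone/H2O, rt) takes the para-unsubstituted phenol to 2-acetyl-3,5-bis(benzyloxy)-1,4-benzoquinone F4. Reduction with Na2S2O4 in THF/H2O then gives hydroquinone 4.

**Risk 3, step 3.** What may go wrong: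
- Claisen–Schmidt condensation may occur between the methyl ketone and an aldehyde group under hot carbonate.
- The doubly ortho-substituted phenoxide may attack sluggishly.
- The hydroquinone may be oxidised by air.

The fallback sets out from 4 and returns at 6. It replaces SNAr by metal-free O-arylation through ligand coupling at trivalent iodine. The salt (4-formylphenyl)(2,4,6-trimethoxyphenyl)iodonium 4-methylbenzenesulfonate F5 is made in one pot from 4-iodobenzaldehyde (mCPBA, TsOH·H2O, then 1,3,5-trimethoxybenzene). It transfers its electron-poor aryl group to the non-chelated phenoxide of 4 (K2CO3, MeCN, rt) and gives 6 without heating.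

## Further compounds

F1 | step 11 | tert-butyl 3-[2,4-bis(benzyloxy)-6-hydroxyphenyl]-3-oxopropanoate | CC(C)(C)OC(=O)CC(=O)c1c(O)cc(OCc2ccccc2)cc1OCc1ccccc1
F2 | step 11 | alkylidene β-keto ester from F1 and 8 (alkene geometry not fixed) | CC(C)(C)OC(=O)C(=Cc1ccc(Oc2c(OCc3ccccc3)cc3occc(=O)c3c2OCc2ccccc2)cc1)C(=O)c1c(O)cc(OCc2ccccc2)cc1OCc1ccccc1
F3 | step 11 | (2S)-3-(tert-butoxycarbonyl)flavanone (C3 labile) | O=C1C(C(=O)OC(C)(C)C)[C@@H](c2ccc(Oc3c(OCc4ccccc4)cc4occc(=O)c4c3OCc3ccccc3)cc2)Oc2cc(OCc3ccccc3)cc(OCc3ccccc3)c21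
F4 | step 2 | 2-acetyl-3,5-bis(benzyloxy)-1,4-benzoquinone | CC(=O)C1=C(OCc2ccccc2)C(=O)C(OCc2ccccc2)=CC1=O
F5 | step 3 | (4-formylphenyl)(2,4,6-trimethoxyphenyl)iodonium 4-methylbenzenesulfonate | O=Cc1ccc([I+]c2c(OC)cc(OC)cc2OC)cc1.Cc1ccc(S(=O)(=O)[O-])cc1
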